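## Retrosynthetic overview

1. Target ⇐ C8 secondary alcohol + O-silylated glycolic acid (last-stage esterification); the C14 acetate is installed early and carried through.
2. The ten-membered carbocycle and the cis-fused α-methylene-γ-lactone come from one open-chain ω-formyl (Z)-2-(bromomethyl)enoate. The C6–C7 bond is made by intramolecular addition of a 2-(methoxycarbonyl)allylchromium (an acrylate β-carbanion, a homoenolate-type donor at C7) to the C6 aldehyde. The carbocycle forms first and the lactone closes onto the new C6 oxygen in the same flask.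
3. Bromo enoate ⇐ Morita–Baylis–Hillman adduct of the C7 α-silyloxy aldehyde with methyl acrylate, then SN2' bromination.
4. C1=C10 alkene (cis in the ring) ⇐ aldol condensation of an (S)-5-(silyloxymethyl)butyrolactone (C7–C10 and C14, C8 stereocentre) with the C1 aldehyde from ozonolysis of (S)-citronellal acetal (C1–C6, C4 stereocentre). Lactone reduction then frees C14–OH and C8–OH.

Assumption: atom labels C1–C14 are germacrane-type positions of the target (C6 = lactone carbinol carbon, C7 = ring-fusion carbon, C8 = glycolate-bearing carbon, C1=C10 = ring alkene, C14 = CH2OAc carbon, C4 = methyl-bearing carbon); compounds 1, 3, 14 and 22 are taken as purchasable.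

## Route

Step 1
Reactants: 1 (S)-5-(hydroxymethyl)dihydrofuran-2(3H)-one
Product: 2 (S)-5-{[(triethylsilyl)oxy]methyl}dihydrofuran-2(3H)-one
Conditions: Et3SiCl, imidazole, CH2Cl2, 0 °C → rt
Reagents that add atoms: chlorotriethylsilane CC[Si](Cl)(CC)CC
Why: Imidazole-promoted silylation of the primary alcohol gives a triethylsilyl ether that survives enolate and hydride chemistry yet can later be oxidised off directly, and the stereocentre (future C8) is not touched.

Step 2
Reactants: 3 (S)-citronellal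
Product: 6 (4S)-6,6-dimethoxy-4-methylhexanal, via dimethyl acetal 4 (not isolated), via ozonide 5 (not isolated)
Conditions: HC(OMe)3, p-TsOH·H2O (1 mol%), CH2Cl2, rt; K2CO3 (solid); O3, −78 °C; then PPh3, −78 °C → rt
Reagents that add atoms: trimethyl orthoformate COC(OC)OC; ozone [O-][O+]=O
Why: Acid-catalysed acetalisation masks the C6 aldehyde, and ozonolysis of the electron-rich trisubstituted alkene with reductive PPh3 work-up then releases the C1 aldehyde without touching the C4 stereocentre.

Step 3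
Reactants: 2 (S)-5-{[(triethylsilyl)oxy]methyl}dihydrofuran-2(3H)-one; 6 (4S)-6,6-dimethoxy-4-methylhexanal
Product: 9 (3E,5S)-3-[(4S)-6,6-dimethoxy-4-methylhexylidene]-5-{[(triethylsilyl)oxy]methyl}dihydrofuran-2(3H)-one, via aldol adduct 7 (not isolated), via mesylate 8 (not isolated)
Conditions: LiN(i-Pr)2, THF, −78 °C; then 6; then MsCl, −78 → 0 °C; then DBU, rt
Reagents that add atoms: none
Why: Aldol addition of the lactone lithium enolate, mesylation and DBU-induced E1cB elimination (aldol condensation) give the thermodynamically favoured E-alkylidene lactone, in which the chain is trans to the carbonyl (future C14) and cis to the ring CH2 (future C9), which is the cis-in-ring geometry of C1=C10.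

Step 4
Reactants: 9 (3E,5S)-3-[(4S)-6,6-dimethoxy-4-methylhexylidene]-5-{[(triethylsilyl)oxy]methyl}dihydrofuran-2(3H)-one
Product: 10 (2S,4E,8S)-4-(hydroxymethyl)-10,10-dimethoxy-8-methyl-1-[(triethylsilyl)oxy]dec-4-en-2-ol
Conditions: i-Bu2AlH (4 equiv), CH2Cl2, −78 → 0 °C; aq. KNaC4H4O6
Reagents that add atoms: none
Why: i-Bu2AlH reduces the conjugated lactone by 1,2-hydride delivery through the lactol to the allylic primary alcohol (C14) and frees the C8 secondary alcohol, leaving the acetal, the silyl ether and the alkene geometry intact.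

Step 5
Reactants: 10 (2S,4E,8S)-4-(hydroxymethyl)-10,10-dimethoxy-8-methyl-1-[(triethylsilyl)oxy]dec-4-en-2-ol
Product: 12 (2E,6S)-2-{(2S)-2-[(tert-butyldimethylsilyl)oxy]-3-[(triethylsilyl)oxy]propyl}-8,8-dimethoxy-6-methyloct-2-en-1-yl acetate, via monoacetate 11 (not isolated)
Conditions: AcCl (1.05 equiv), 2,4,6-collidine, CH2Cl2, −78 °C; then imidazole, t-BuMe2SiCl, DMF, rt
Reagents that add atoms: acetyl chloride CC(Cl)=O; tert-butyldimethylsilyl chloride CC(C)(C)[Si](C)(C)Cl
Why: Acetyl chloride with collidine at −78 °C acylates the unhindered primary allylic alcohol selectively over the secondary one, and the remaining C8 hydroxyl is then silylated in the same flask (chemoselective protection, no stereocentre involved).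

Step 6
Reactants: 12 (2E,6S)-2-{(2S)-2-[(tert-butyldimethylsilyl)oxy]-3-[(triethylsilyl)oxy]propyl}-8,8-dimethoxy-6-methyloct-2-en-1-yl acetate
Product: 13 (2E,6S)-2-{(2S)-2-[(tert-butyldimethylsilyl)oxy]-3-oxopropyl}-8,8-dimethoxy-6-methyloct-2-en-1-yl acetate
Conditions: (COCl)2, DMSO, CH2Cl2, −78 → −40 °C; then Et3N, −78 → 0 °C
Reagents that add atoms: none
Why: Under Swern conditions a primary triethylsilyl ether is cleaved by the chlorosulfonium reagent and oxidised directly to the aldehyde while the secondary TBS ether, the acetal and the acetate are inert (oxidative desilylation), and the low temperature protects the α-stereocentre C8.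

Step 7
Reactants: 13 (2E,6S)-2-{(2S)-2-[(tert-butyldimethylsilyl)oxy]-3-oxopropyl}-8,8-dimethoxy-6-methyloct-2-en-1-yl acetate; 14 methyl acrylate
Product: 15 methyl (4S,6E,10S)-6-(acetoxymethyl)-4-[(tert-butyldimethylsilyl)oxy]-3-hydroxy-12,12-dimethoxy-10-methyl-2-methylidenedodec-6-enoate (C3 epimer mixture)
Conditions: methyl acrylate (10 equiv, neat), 3-hydroxyquinuclidine (0.3 equiv), rt
Reagents that add atoms: none
Why: The Morita–Baylis–Hillman reaction adds the acrylate α-carbon to the activated α-silyloxy aldehyde and so installs C11–C13; the new carbinol centre (C7) forms as a mixture that is erased in step 8.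

Step 8
Reactants: 15 methyl (4S,6E,10S)-6-(acetoxymethyl)-4-[(tert-butyldimethylsilyl)oxy]-3-hydroxy-12,12-dimethoxy-10-methyl-2-methylidenedodec-6-enoate
Product: 16 methyl (2Z,4S,6E,10S)-6-(acetoxymethyl)-2-(bromomethyl)-4-[(tert-butyldimethylsilyl)oxy]-12,12-dimethoxy-10-methyldodeca-2,6-dienoate
Conditions: NBS, Me2S, CH2Cl2, 0 °C; then 15, −20 °C → rt
Reagents that add atoms: N-bromosuccinimide O=C1CCC(=O)N1Br
Why: Corey–Kim-type activation of the allylic alcohol and SN2' attack of bromide at the terminal methylene give the conjugated, thermodynamically preferred Z allylic bromide (C8 cis to CH2Br) under neutral conditions that spare the acetal and the silyl ether.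

Step 9
Reactants: 16 methyl (2Z,4S,6E,10S)-6-(acetoxymethyl)-2-(bromomethyl)-4-[(tert-butyldimethylsilyl)oxy]-12,12-dimethoxy-10-methyldodeca-2,6-dienoate
Product: 17 methyl (2Z,4S,6E,10S)-6-(acetoxymethyl)-2-(bromomethyl)-4-[(tert-butyldimethylsilyl)oxy]-10-methyl-12-oxododeca-2,6-dienoate
Conditions: 10% aq. oxalic acid on SiO2, CH2Cl2, rt
Reagents that add atoms: water O
Why: Mild acid hydrolysis of the dimethyl acetal on wet silica frees the C6 aldehyde while the secondary TBS ether, the allylic acetate and the allylic bromide survive.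

Step 10
Reactants: 17 methyl (2Z,4S,6E,10S)-6-(acetoxymethyl)-2-(bromomethyl)-4-[(tert-butyldimethylsilyl)oxy]-10-methyl-12-oxododeca-2,6-dienoate
Product: 20 [(3aS,4S,6E,10S,11aS)-4-[(tert-butyldimethylsilyl)oxy]-10-methyl-3-methylidene-2-oxo-2,3,3a,4,5,8,9,10,11,11a-decahydrocyclodeca[b]furan-6-yl]methyl acetate, via allylchromium dichloride 18 (not isolated), via hydroxy ester 19 (not isolated)
Conditions: CrCl2 (10 equiv), THF, rt, slow addition of 17 (final 3 mM); 1 M HCl; then p-TsOH·H2O (cat.), CH2Cl2, rt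
Reagents that add atoms: none
Why: In this intramolecular Nozaki–Hiyama (Barbier-type) allylation, CrCl2 turns the electrophilic bromomethyl acrylate into a nucleophilic 2-(methoxycarbonyl)allyl species of trivalent chromium that attacks the C6 aldehyde through its γ-carbon C7 in a chair-like closed transition state; the ester-stabilised geometry with C8 cis to CH2Cr gives the 6,7-syn adduct (cis-fused lactone after acid-catalysed lactonisation), and with C8–H eclipsing the alkene to avoid A(1,3) strain the aldehyde, tethered through C9, is predicted to add anti to the bulky OTBS group and so give (6S,7S) from (8S).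

Step 11
Reactants: 20 [(3aS,4S,6E,10S,11aS)-4-[(tert-butyldimethylsilyl)oxy]-10-methyl-3-methylidene-2-oxo-2,3,3a,4,5,8,9,10,11,11a-decahydrocyclodeca[b]furan-6-yl]methyl acetate
Product: 21 [(3aR,4S,6E,10S,11aS)-4-hydroxy-10-methyl-3-methylidene-2-oxo-2,3,3a,4,5,8,9,10,11,11a-decahydrocyclodeca[b]furan-6-yl]methyl acetate
Conditions: HF·pyridine, pyridine, THF, 0 °C → rt
Reagents that add atoms: none
Why: Buffered HF·pyridine cleaves the secondary TBS ether without base, so the α-methylene lactone, the acetate and the lactone regiochemistry are preserved (the 3a descriptor changes only because the priority order changes).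

Step 12
Reactants: 21 [(3aR,4S,6E,10S,11aS)-4-hydroxy-10-methyl-3-methylidene-2-oxo-2,3,3a,4,5,8,9,10,11,11a-decahydrocyclodeca[b]furan-6-yl]methyl acetate; 22 2-[(tert-butyldimethylsilyl)oxy]acetic acid
Product: 24 target CNP0156635.1 [(3aS,4S,6E,10S,11aS)-4-(2-hydroxyacetoxy)-10-methyl-3-methylidene-2-oxo-2,3,3a,4,5,8,9,10,11,11a-decahydrocyclodeca[b]furan-6-yl]methyl acetate, via silyl glycolate ester 23 (not isolated)
Conditions: 22, DCC, DMAP (cat.), CH2Cl2, 0 °C → rt; then HF·pyridine, THF, 0 °C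
Reagents that add atoms: none
Why: Steglich esterification acylates the C8 hydroxyl with retention, and the primary TBS ether of the glycolate is then removed in the same flask with HF·pyridine, leaving the acetate and the lactone intact.

## Compound list

1 | (S)-5-(hydroxymethyl)dihydrofuran-2(3H)-one | O=C1CC[C@H](O1)CO | starting material
2 | (S)-5-{[(triethylsilyl)oxy]methyl}dihydrofuran-2(3H)-one | O=C1CC[C@H](O1)CO[Si](CC)(CC)CC | intermediate
3 | (S)-citronellal, (3S)-3,7-dimethyloct-6-enal | O=CC[C@@H](C)CCC=C(C)C | starting material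
4 | (S)-citronellal dimethyl acetal, (6S)-8,8-dimethoxy-2,6-dimethyloct-2-ene | COC(OC)C[C@@H](C)CCC=C(C)C | intermediate (not isolated)
5 | ozonide of 4, 3-[(3S)-5,5-dimethoxy-3-methylpentyl]-5,5-dimethyl-1,2,4-trioxolane | COC(OC)C[C@@H](C)CCC1OOC(C)(C)O1 | intermediate (not isolated)
6 | (4S)-6,6-dimethoxy-4-methylhexanal | COC(OC)C[C@@H](C)CCC=O | intermediate
7 | aldol adduct, (5S)-3-[(4S)-1-hydroxy-6,6-dimethoxy-4-methylhexyl]-5-{[(triethylsilyl)oxy]methyl}dihydrofuran-2(3H)-one (mixture at the two new centres) | COC(OC)C[C@@H](C)CCC(O)C1C(=O)O[C@H](CO[Si](CC)(CC)CC)C1 | intermediate (not isolated)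
8 | methanesulfonate of 7 | COC(OC)C[C@@H](C)CCC(OS(C)(=O)=O)C1C(=O)O[C@H](CO[Si](CC)(CC)CC)C1 | intermediate (not isolated)
9 | (3E,5S)-3-[(4S)-6,6-dimethoxy-4-methylhexylidene]-5-{[(triethylsilyl)oxy]methyl}dihydrofuran-2(3H)-one | COC(OC)C[C@@H](C)CC/C=C1/C(=O)O[C@H](CO[Si](CC)(CC)CC)C1 | intermediate
10 | (2S,4E,8S)-4-(hydroxymethyl)-10,10-dimethoxy-8-methyl-1-[(triethylsilyl)oxy]dec-4-en-2-ol | COC(OC)C[C@@H](C)CC/C=C(/CO)C[C@H](O)CO[Si](CC)(CC)CC | intermediate
11 | (2E,6S)-2-{(2S)-2-hydroxy-3-[(triethylsilyl)oxy]propyl}-8,8-dimethoxy-6-methyloct-2-en-1-yl acetate | COC(OC)C[C@@H](C)CC/C=C(/COC(C)=O)C[C@H](O)CO[Si](CC)(CC)CC | intermediate (not isolated)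
12 | (2E,6S)-2-{(2S)-2-[(tert-butyldimethylsilyl)oxy]-3-[(triethylsilyl)oxy]propyl}-8,8-dimethoxy-6-methyloct-2-en-1-yl acetate | COC(OC)C[C@@H](C)CC/C=C(/COC(C)=O)C[C@H](O[Si](C)(C)C(C)(C)C)CO[Si](CC)(CC)CC | intermediate
13 | (2E,6S)-2-{(2S)-2-[(tert-butyldimethylsilyl)oxy]-3-oxopropyl}-8,8-dimethoxy-6-methyloct-2-en-1-yl acetate | COC(OC)C[C@@H](C)CC/C=C(/COC(C)=O)C[C@H](O[Si](C)(C)C(C)(C)C)C=O | intermediate
14 | methyl acrylate | C=CC(=O)OC | starting material
15 | methyl (4S,6E,10S)-6-(acetoxymethyl)-4-[(tert-butyldimethylsilyl)oxy]-3-hydroxy-12,12-dimethoxy-10-methyl-2-methylidenedodec-6-enoate (C3 epimers) | COC(OC)C[C@@H](C)CC/C=C(/COC(C)=O)C[C@H](O[Si](C)(C)C(C)(C)C)C(O)C(=C)C(=O)OC | intermediate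
16 | methyl (2Z,4S,6E,10S)-6-(acetoxymethyl)-2-(bromomethyl)-4-[(tert-butyldimethylsilyl)oxy]-12,12-dimethoxy-10-methyldodeca-2,6-dienoate | COC(OC)C[C@@H](C)CC/C=C(/COC(C)=O)C[C@H](O[Si](C)(C)C(C)(C)C)/C=C(\CBr)C(=O)OC | intermediate
17 | methyl (2Z,4S,6E,10S)-6-(acetoxymethyl)-2-(bromomethyl)-4-[(tert-butyldimethylsilyl)oxy]-10-methyl-12-oxododeca-2,6-dienoate | O=CC[C@@H](C)CC/C=C(/COC(C)=O)C[C@H](O[Si](C)(C)C(C)(C)C)/C=C(\CBr)C(=O)OC | intermediate
18 | allylchromium dichloride derived from 17 (CH2Br replaced by CH2CrCl2, trivalent chromium) | O=CC[C@@H](C)CC/C=C(/COC(C)=O)C[C@H](O[Si](C)(C)C(C)(C)C)/C=C(\C[Cr](Cl)Cl)C(=O)OC | intermediate (not isolated)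
19 | methyl 2-[(1S,2S,4E,8S,10S)-4-(acetoxymethyl)-2-[(tert-butyldimethylsilyl)oxy]-10-hydroxy-8-methylcyclodec-4-en-1-yl]prop-2-enoate | C=C(C(=O)OC)[C@H]1[C@@H](O)C[C@@H](C)CC/C=C(/COC(C)=O)C[C@@H]1O[Si](C)(C)C(C)(C)C | intermediate (not isolated)
20 | [(3aS,4S,6E,10S,11aS)-4-[(tert-butyldimethylsilyl)oxy]-10-methyl-3-methylidene-2-oxo-2,3,3a,4,5,8,9,10,11,11a-decahydrocyclodeca[b]furan-6-yl]methyl acetate | C=C1C(=O)O[C@H]2C[C@@H](C)CC/C=C(/COC(C)=O)C[C@H](O[Si](C)(C)C(C)(C)C)[C@@H]12 | intermediate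
21 | [(3aR,4S,6E,10S,11aS)-4-hydroxy-10-methyl-3-methylidene-2-oxo-2,3,3a,4,5,8,9,10,11,11a-decahydrocyclodeca[b]furan-6-yl]methyl acetate | C=C1C(=O)O[C@H]2C[C@@H](C)CC/C=C(/COC(C)=O)C[C@H](O)[C@@H]12 | intermediate
22 | 2-[(tert-butyldimethylsilyl)oxy]acetic acid | O=C(O)CO[Si](C)(C)C(C)(C)C | starting material
23 | (3aS,4S,6E,10S,11aS)-6-(acetoxymethyl)-10-methyl-3-methylidene-2-oxo-2,3,3a,4,5,8,9,10,11,11a-decahydrocyclodeca[b]furan-4-yl 2-[(tert-butyldimethylsilyl)oxy]acetate | C=C1C(=O)O[C@H]2C[C@@H](C)CC/C=C(/COC(C)=O)C[C@H](OC(=O)CO[Si](C)(C)C(C)(C)C)[C@@H]12 | intermediate (not isolated)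
24 | CNP0156635.1, [(3aS,4S,6E,10S,11aS)-4-(2-hydroxyacetoxy)-10-methyl-3-methylidene-2-oxo-2,3,3a,4,5,8,9,10,11,11a-decahydrocyclodeca[b]furan-6-yl]methyl acetate | C=C1C(=O)O[C@H]2C[C@@H](C)CC/C=C(/COC(C)=O)C[C@H](OC(=O)CO)[C@@H]12 | target

## Step count and risks

Total step count: 12. Longest linear sequence: 11 steps (from 1 through steps 1 and 3–12, or from 3 through steps 2–12).

Three steps most likely to fail:

Step 10 (macrocyclisation). The risks are oligomerisation and addition to the wrong face of C7; the facial preference rests on an acyclic model and is not proven for this ring. The fallback replaces the organochromium by a configurationally stable allylboronate that cyclises thermally in a metal-free closed chair transition state. It sets out from 15. Acetylation (Ac2O, pyridine, DMAP) gives the allylic acetate F1. CuCl/KOt-Bu-catalysed SN2' borylation with B2pin2, which touches only the acrylate-activated acetate, gives the pinacol allylboronate acetal F2 with C8 cis to CH2B. Oxalic acid on wet SiO2 releases the allylboronate aldehyde F3, which is heated at high dilution (toluene, 80 °C, Sc(OTf)3 if needed) for intramolecular allylboration. Aqueous work-up gives hydroxy ester 19, where the fallback comes back to the route and is lactonised to 20 with p-TsOH as in step 10.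

Step 7 (Morita–Baylis–Hillman reaction). The risks are slow conversion and amine-induced epimerisation of the α-silyloxy aldehyde at C8. The fallback uses a stoichiometric acrylate α-anion equivalent at low temperature. It sets out from 13. Addition of the lithium enolate of methyl 3-(dimethylamino)propanoate (LiN(i-Pr)2, THF, −78 °C) gives the amino aldol F4. MeI gives the trimethylammonium iodide F5. Aqueous NaHCO3/CH2Cl2 then eliminates trimethylamine and returns to 15.

Step 6 (direct Swern oxidation of the primary triethylsilyl ether). The risks are incomplete silyl cleavage or acetal damage. The fallback separates deprotection and oxidation. It sets out from 12. PPTS in MeOH at 0 °C removes only the primary triethylsilyl group to give the primary alcohol F6, and Dess–Martin periodinane (NaHCO3, CH2Cl2) oxidises it to 13, where the route continues.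

Further compounds
F1 | step 10 | methyl (4S,6E,10S)-3-acetoxy-6-(acetoxymethyl)-4-[(tert-butyldimethylsilyl)oxy]-12,12-dimethoxy-10-methyl-2-methylidenedodec-6-enoate | COC(OC)C[C@@H](C)CC/C=C(/COC(C)=O)C[C@H](O[Si](C)(C)C(C)(C)C)C(OC(C)=O)C(=C)C(=O)OC
F2 | step 10 | pinacol allylboronate acetal, 16 with CH2Br replaced by CH2B(pin) | COC(OC)C[C@@H](C)CC/C=C(/COC(C)=O)C[C@H](O[Si](C)(C)C(C)(C)C)/C=C(\CB1OC(C)(C)C(C)(C)O1)C(=O)OC
F3 | step 10 | pinacol allylboronate aldehyde, 17 with CH2Br replaced by CH2B(pin) | O=CC[C@@H](C)CC/C=C(/COC(C)=O)C[C@H](O[Si](C)(C)C(C)(C)C)/C=C(\CB1OC(C)(C)C(C)(C)O1)C(=O)OC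
F4 | step 7 | methyl (4S,6E,10S)-6-(acetoxymethyl)-4-[(tert-butyldimethylsilyl)oxy]-2-[(dimethylamino)methyl]-3-hydroxy-12,12-dimethoxy-10-methyldodec-6-enoate | COC(OC)C[C@@H](C)CC/C=C(/COC(C)=O)C[C@H](O[Si](C)(C)C(C)(C)C)C(O)C(CN(C)C)C(=O)OC
F5 | step 7 | trimethylammonium iodide of F4 | COC(OC)C[C@@H](C)CC/C=C(/COC(C)=O)C[C@H](O[Si](C)(C)C(C)(C)C)C(O)C(C[N+](C)(C)C)C(=O)OC.[I-]
F6 | step 6 | (2E,6S)-2-{(2S)-2-[(tert-butyldimethylsilyl)oxy]-3-hydroxypropyl}-8,8-dimethoxy-6-methyloct-2-en-1-yl acetate | COC(OC)C[C@@H](C)CC/C=C(/COC(C)=O)C[C@H](O[Si](C)(C)C(C)(C)C)CO
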